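The route rests on disconnecting the C2–C3 bond of the dihydrofuran ring. C2 is benzylic and bound to O1, so in the opened form it is the hydridic CH2 of a 3,4,5-trimethoxybenzyl aryl ether lying five atoms from C3. An enantioselective dirhodium-catalysed C–H insertion of a donor/donor carbene at C3, generated from an acetophenone hydrazone, closes the five-membered ring and sets C2 and C3 in one operation from an achiral ketone. Acid equilibration at C2 then gives the trans pair, and the C5 quaternary centre (allyl, OMe) of the cyclohexadienone ring is installed last by reagent-controlled oxidative dearomatising allylation of the 5-methoxy-6-hydroxy arene.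

Key step: step 5

Remark: the insertion in step 5 is assumed to give the cis-2,3 isomer, as is usual for donor/donor carbenes inserting into benzylic ethers; step 6 then corrects C2.

Step 1
Reactants: 1 3-(benzyloxy)-4-methoxybenzaldehyde
Product: 3 3-(benzyloxy)-4-methoxyphenol, via aryl formate 2 (not isolated)
Conditions: mCPBA, CH2Cl2, 0 °C to rt; then K2CO3 (cat.), MeOH, rt
Reagents that add atoms: mCPBA, OOC(=O)c1cccc(Cl)c1
Why: Baeyer–Villiger oxidation of the electron-rich aldehyde (Dakin-type aryl migration) should give the aryl formate, which is transesterified to the phenol while the benzyl ether stays intact.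

Step 2
Reactants: 3 3-(benzyloxy)-4-methoxyphenol
Product: 4 1-[4-(benzyloxy)-2-hydroxy-5-methoxyphenyl]ethan-1-one
Conditions: AcOH, BF3·OEt2, 70 °C; then aq. NaOAc
Reagents that add atoms: acetic acid, CC(=O)O
Why: Friedel–Crafts C-acylation of the phenol should occur at the only unhindered doubly activated site (ortho to OH, para to OBn), and chelation of the resulting ortho-hydroxy ketone prevents a second acylation.

Step 3
Reactants: 4 1-[4-(benzyloxy)-2-hydroxy-5-methoxyphenyl]ethan-1-one; 5 5-(chloromethyl)-1,2,3-trimethoxybenzene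
Product: 6 1-{4-(benzyloxy)-5-methoxy-2-[(3,4,5-trimethoxybenzyl)oxy]phenyl}ethan-1-one
Conditions: K2CO3, KI (cat.), DMF, 70 °C
Reagents that add atoms: none
Why: Williamson etherification of the hydrogen-bonded phenol with the reactive benzylic chloride installs the O1–CH2Ar unit whose CH2 becomes C2.

Step 4
Reactants: 6 1-{4-(benzyloxy)-5-methoxy-2-[(3,4,5-trimethoxybenzyl)oxy]phenyl}ethan-1-one
Product: 7 (E)-{1-[4-(benzyloxy)-5-methoxy-2-((3,4,5-trimethoxybenzyl)oxy)phenyl]ethylidene}hydrazine
Conditions: N2H4·H2O (excess), AcOH (cat.), EtOH, 80 °C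
Reagents that add atoms: hydrazine (as hydrate), NN
Why: Condensation of the aryl methyl ketone with excess hydrazine should give the free hydrazone (the excess suppresses azine formation), the precursor of the diazoalkane.

Step 5
Reactants: 7 (E)-{1-[4-(benzyloxy)-5-methoxy-2-((3,4,5-trimethoxybenzyl)oxy)phenyl]ethylidene}hydrazine
Product: 9 (2R,3S)-6-(benzyloxy)-5-methoxy-3-methyl-2-(3,4,5-trimethoxyphenyl)-2,3-dihydro-1-benzofuran (cis), via diazoalkane 8 (not isolated)
Conditions: activated MnO2, CH2Cl2, 0 °C; filtration; filtrate added slowly to Rh2(PTAD)4 (dirhodium tetrakis[(1-adamantyl)(phthalimido)acetate], 1 mol %, one antipode), CH2Cl2, −20 to 0 °C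
Reagents that add atoms: none
Why: MnO2 dehydrogenates hydrazone 7 to the aryl(methyl)diazomethane 8, which Rh2(PTAD)4 converts with loss of N2 into a donor/donor rhodium carbene at the future C3. The carbene carbon takes up the hydridic C–H bond of the ortho O–CH2Ar group (alpha to O1 and benzylic to the trimethoxyphenyl ring) in an asynchronous hydride-transfer/C–C bond-forming insertion, so that the C2–C3 bond is made as the ring closes. The closest known reaction type is the enantioselective intramolecular 1,5-C–H insertion of hydrazone-derived donor/donor rhodium carbenes into benzylic ethers to give 2,3-dihydrobenzofurans. The dihydrofuran ring (O1, C2, C3, C3a, C7a) closes through a five-membered cyclic transition state at the carbene carbon. C2 and C3 are both set by the chiral dirhodium tetracarboxylate (catalyst control on an achiral substrate; the catalyst antipode that delivers 3S is taken), and the insertion is expected to give the cis 2,3-relationship, hence (2R,3S). The step needs insertion to outrun 1,2-hydride shift from the methyl group and azine formation, which the doubly activated C–H bond five atoms away, low temperature, slow addition of 8 and the bulky phthalimido carboxylate ligands should secure, while the O6-benzyl and methoxy C–H bonds are out of reach.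

Step 6
Reactants: 9 (2R,3S)-6-(benzyloxy)-5-methoxy-3-methyl-2-(3,4,5-trimethoxyphenyl)-2,3-dihydro-1-benzofuran (cis)
Product: 10 (2S,3S)-6-(benzyloxy)-5-methoxy-3-methyl-2-(3,4,5-trimethoxyphenyl)-2,3-dihydro-1-benzofuran (trans)
Conditions: BF3·OEt2 (0.5 equiv), CH2Cl2, −40 to 0 °C
Reagents that add atoms: none
Why: Lewis-acid ionisation of the C2–O1 bond gives a phenol-tethered 3,4,5-trimethoxybenzylic cation that recloses to the thermodynamically preferred trans-2,3 arrangement (known acid-mediated cis-to-trans equilibration of 2-aryl-2,3-dihydrobenzofurans), inverting only C2 and leaving C3 untouched.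

Step 7
Reactants: 10 (2S,3S)-6-(benzyloxy)-5-methoxy-3-methyl-2-(3,4,5-trimethoxyphenyl)-2,3-dihydro-1-benzofuran (trans)
Product: 11 (2S,3S)-5-methoxy-3-methyl-2-(3,4,5-trimethoxyphenyl)-2,3-dihydro-1-benzofuran-6-ol
Conditions: H2 (1 atm), 10% Pd/C, EtOAc, rt
Reagents that add atoms: none
Why: Hydrogenolysis of the primary O-benzyl ether should be much faster than cleavage of the hindered cyclic secondary C2–O1 bond, and it leaves the methyl ethers and both stereocentres untouched.

Step 8
Reactants: 11 (2S,3S)-5-methoxy-3-methyl-2-(3,4,5-trimethoxyphenyl)-2,3-dihydro-1-benzofuran-6-ol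
Product: 12 (2S,3S,5R)-5-methoxy-3-methyl-5-(prop-2-en-1-yl)-2-(3,4,5-trimethoxyphenyl)-3,5-dihydro-1-benzofuran-6(2H)-one
Conditions: the appropriate enantiomer of ArI(OAc)2 (lactate-derived C2-symmetric aryl-λ3-iodane diacetate, Ar = 2,6-bis[(1-methoxy-1-oxopropan-2-yl)oxy]phenyl), allylSiMe3 (excess), CH2Cl2/(CF3)2CHOH, −60 to −30 °C; aq. NaHCO3; product kept below 25 °C
Reagents that add atoms: allyltrimethylsilane, C=CC[Si](C)(C)C
Why: Proposed new method: the phenol oxygen O6 should exchange an acetate on the chiral trivalent-iodine reagent, which makes C5 electrophilic (the methoxy-bearing ortho carbon, where 2-methoxyphenols accept nucleophiles in such oxidations), and the C2-symmetric lactate arms shield one face, so that allyltrimethylsilane attacks C5 from the open face in an SN2'-type step as the aryl iodide leaves and acetate removes silicon (Hosomi–Sakurai-type umpolung allylation); the closest known reaction types are the racemic PhI(OCOCF3)2-mediated ortho-allylation of 2-alkoxyarenols with allylsilanes and the enantioselective ortho-dearomatisation of phenols by chiral aryl-λ3-iodanes; the (5R) configuration is reagent-controlled because C2 and C3 are too remote to bias it, and the reagent antipode is chosen accordingly.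

Compound list
1 | 3-(benzyloxy)-4-methoxybenzaldehyde | COc1ccc(C=O)cc1OCc1ccccc1 | starting material
2 | 3-(benzyloxy)-4-methoxyphenyl formate | COc1ccc(OC=O)cc1OCc1ccccc1 | intermediate
3 | 3-(benzyloxy)-4-methoxyphenol | COc1ccc(O)cc1OCc1ccccc1 | intermediate
4 | 1-[4-(benzyloxy)-2-hydroxy-5-methoxyphenyl]ethan-1-one | CC(=O)c1cc(OC)c(OCc2ccccc2)cc1O | intermediate
5 | 5-(chloromethyl)-1,2,3-trimethoxybenzene (3,4,5-trimethoxybenzyl chloride) | COc1cc(CCl)cc(OC)c1OC | starting material
6 | 1-{4-(benzyloxy)-5-methoxy-2-[(3,4,5-trimethoxybenzyl)oxy]phenyl}ethan-1-one | CC(=O)c1cc(OC)c(OCc2ccccc2)cc1OCc1cc(OC)c(OC)c(OC)c1 | intermediate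
7 | (E)-{1-[4-(benzyloxy)-5-methoxy-2-((3,4,5-trimethoxybenzyl)oxy)phenyl]ethylidene}hydrazine | C/C(=N\N)c1cc(OC)c(OCc2ccccc2)cc1OCc1cc(OC)c(OC)c(OC)c1 | intermediate
8 | 1-(benzyloxy)-4-(1-diazoethyl)-2-methoxy-5-[(3,4,5-trimethoxybenzyl)oxy]benzene | CC(=[N+]=[N-])c1cc(OC)c(OCc2ccccc2)cc1OCc1cc(OC)c(OC)c(OC)c1 | intermediate
9 | (2R,3S)-6-(benzyloxy)-5-methoxy-3-methyl-2-(3,4,5-trimethoxyphenyl)-2,3-dihydro-1-benzofuran (cis) | COc1cc2c(cc1OCc1ccccc1)O[C@@H](c1cc(OC)c(OC)c(OC)c1)[C@H]2C | intermediate
10 | (2S,3S)-6-(benzyloxy)-5-methoxy-3-methyl-2-(3,4,5-trimethoxyphenyl)-2,3-dihydro-1-benzofuran (trans) | COc1cc2c(cc1OCc1ccccc1)O[C@H](c1cc(OC)c(OC)c(OC)c1)[C@H]2C | intermediate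
11 | (2S,3S)-5-methoxy-3-methyl-2-(3,4,5-trimethoxyphenyl)-2,3-dihydro-1-benzofuran-6-ol | COc1cc2c(cc1O)O[C@H](c1cc(OC)c(OC)c(OC)c1)[C@H]2C | intermediate
12 | (2S,3S,5R)-5-methoxy-3-methyl-5-(prop-2-en-1-yl)-2-(3,4,5-trimethoxyphenyl)-3,5-dihydro-1-benzofuran-6(2H)-one | C=CC[C@@]1(OC)C=C2C(=CC1=O)O[C@H](c1cc(OC)c(OC)c(OC)c1)[C@H]2C | target

Total step count: 8. Longest linear sequence: 8 steps (from 1).

Steps most likely to fail

Step 8 (proposed new method). Facial control at C5 may be lost if the phenol is oxidised to a free phenoxenium ion before the allylsilane attacks, so that the reagent no longer differentiates the two faces. Any allyl delivered instead to C3a anti to the 3-methyl group would be expected to converge on 12 by a suprafacial Cope shift on gentle warming. The fallback uses known chemistry, sets out from 11 and returns at 12. Oxidative ortho-allylation with achiral PhI(OCOCF3)2 and allylSiMe3 in CH2Cl2 at −78 °C should give 12 together with its C5 epimer, (2S,3S,5S)-5-methoxy-3-methyl-5-(prop-2-en-1-yl)-2-(3,4,5-trimethoxyphenyl)-3,5-dihydro-1-benzofuran-6(2H)-one F1, as diastereomers to be separated by chromatography. F1 is recycled: heating in toluene at about 110 °C should bring about the retro-Claisen shift typical of 6-allyl-6-methoxycyclohexa-2,4-dienones to the aryl allyl ether (2S,3S)-5-methoxy-3-methyl-6-(prop-2-en-1-yloxy)-2-(3,4,5-trimethoxyphenyl)-2,3-dihydro-1-benzofuran F2. Pd(PPh3)4 with morpholine then returns phenol 11 for another pass.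

Step 5. 1,2-Hydride migration from the methyl group of the carbene (giving the styrene) or azine formation may outrun insertion, or the enantio-induction may be insufficient. The fallback replaces the donor/donor carbene by a donor/acceptor carbene, sets out from ketone 6 and returns at 10 (steps 4 to 6 are bypassed). Oxidative 1,2-aryl shift (PhI(OAc)2, HC(OMe)3, H2SO4 cat., MeOH) should give methyl 2-{4-(benzyloxy)-5-methoxy-2-[(3,4,5-trimethoxybenzyl)oxy]phenyl}acetate F3. Diazo transfer (4-acetamidobenzenesulfonyl azide, DBU, MeCN) gives the aryldiazoacetate F4. Rh2(PTTL)4 (dirhodium tetrakis[N-phthaloyl-tert-leucinate], the enantiomer needed for 2S) should effect the same C–H insertion to the cis ester methyl (2S,3R)-6-(benzyloxy)-5-methoxy-2-(3,4,5-trimethoxyphenyl)-2,3-dihydro-1-benzofuran-3-carboxylate F5. NaOMe in MeOH epimerises C3 through the ester enolate to the trans ester, the (2S,3S) isomer F6. LiAlH4 gives the primary alcohol [(2S,3R)-6-(benzyloxy)-5-methoxy-2-(3,4,5-trimethoxyphenyl)-2,3-dihydro-1-benzofuran-3-yl]methanol F7, TsCl/pyridine gives its tosylate F8, and LiBHEt3 reduces F8 to the 3-methyl compound 10.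

Step 6. In the ring-opened benzylic cation a 1,2-hydride shift from C3 or loss of a proton to the stilbene may compete with reclosure, eroding the configuration at C3 or consuming material. The fallback replaces the cationic pathway by a radical one, sets out from 9 and returns at 10 without new compounds. Reversible hydrogen-atom abstraction at C2–H (the weakest C–H bond, benzylic and alpha to O1, and polarity-matched for an electrophilic thiyl radical) with a thiol such as triisopropylsilanethiol and a photochemical or thermal radical initiator should equilibrate C2 to the trans isomer, as in known thiyl-radical epimerisations of benzylic and alpha-heteroatom stereocentres.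

Further compounds
F1 | step 8 | (2S,3S,5S)-5-methoxy-3-methyl-5-(prop-2-en-1-yl)-2-(3,4,5-trimethoxyphenyl)-3,5-dihydro-1-benzofuran-6(2H)-one | C=CC[C@]1(OC)C=C2C(=CC1=O)O[C@H](c1cc(OC)c(OC)c(OC)c1)[C@H]2C
F2 | step 8 | (2S,3S)-5-methoxy-3-methyl-6-(prop-2-en-1-yloxy)-2-(3,4,5-trimethoxyphenyl)-2,3-dihydro-1-benzofuran | COc1cc2c(cc1OCC=C)O[C@H](c1cc(OC)c(OC)c(OC)c1)[C@H]2C
F3 | step 5 | methyl 2-{4-(benzyloxy)-5-methoxy-2-[(3,4,5-trimethoxybenzyl)oxy]phenyl}acetate | COC(=O)Cc1cc(OC)c(OCc2ccccc2)cc1OCc1cc(OC)c(OC)c(OC)c1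
F4 | step 5 | methyl 2-{4-(benzyloxy)-5-methoxy-2-[(3,4,5-trimethoxybenzyl)oxy]phenyl}-2-diazoacetate | COC(=O)C(=[N+]=[N-])c1cc(OC)c(OCc2ccccc2)cc1OCc1cc(OC)c(OC)c(OC)c1
F5 | step 5 | methyl (2S,3R)-6-(benzyloxy)-5-methoxy-2-(3,4,5-trimethoxyphenyl)-2,3-dihydro-1-benzofuran-3-carboxylate (cis) | COc1cc2c(cc1OCc1ccccc1)O[C@H](c1cc(OC)c(OC)c(OC)c1)[C@@H]2C(=O)OC
F6 | step 5 | methyl (2S,3S)-6-(benzyloxy)-5-methoxy-2-(3,4,5-trimethoxyphenyl)-2,3-dihydro-1-benzofuran-3-carboxylate (trans) | COc1cc2c(cc1OCc1ccccc1)O[C@H](c1cc(OC)c(OC)c(OC)c1)[C@H]2C(=O)OC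
F7 | step 5 | [(2S,3R)-6-(benzyloxy)-5-methoxy-2-(3,4,5-trimethoxyphenyl)-2,3-dihydro-1-benzofuran-3-yl]methanol | COc1cc2c(cc1OCc1ccccc1)O[C@H](c1cc(OC)c(OC)c(OC)c1)[C@H]2CO
F8 | step 5 | [(2S,3R)-6-(benzyloxy)-5-methoxy-2-(3,4,5-trimethoxyphenyl)-2,3-dihydro-1-benzofuran-3-yl]methyl 4-methylbenzenesulfonate | COc1cc2c(cc1OCc1ccccc1)O[C@H](c1cc(OC)c(OC)c(OC)c1)[C@H]2COS(=O)(=O)c1ccc(C)cc1
F0 | step 6 | none | none
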